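## Retrosynthetic overview
1. The target comes from its 4'-O-MOM ether; the last step only frees the phenol, and C-3 is already set.
2. Rings A and C are disconnected together, back to an (S)-α-aryl epoxy ketone carrying a 4-methoxy-2-pyranone. Forward: pyranone methanolysis, Claisen closure (ring A), then phenoxide attack on the epoxide CH2 (ring C).
3. The epoxy ketone comes from 6-lithiomethyl-4-methoxy-2-pyranone and an (S)-2-arylglycidaldehyde, by addition and oxidation in the same flask (C-4/C-4a bond).
4. The C-3 stereocentre comes from amine-catalysed H2O2 epoxidation of a 2-arylacrolein. That enal is made from the benzaldehyde by two C1 homologations (Wittig, Mannich methylenation).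
5. Ring B is bought as 4-hydroxy-2-methoxybenzaldehyde and prenylated by directed ortho-metalation. Ring order: B (bought), then A, then C, the last two in one flask.

Abbreviation: Ar = 2-methoxy-4-(methoxymethoxy)-3-(3-methylbut-2-en-1-yl)phenyl.

The catalyst enantiomer that gives the S epoxide is the one used in step 5. The sense is checked on the first batch, and both enantiomers of the catalyst are equally available.

## Route

Step 1
Reactants: 1 4-hydroxy-2-methoxybenzaldehyde
Product: 2 2-methoxy-4-(methoxymethoxy)benzaldehyde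
Conditions: MOMCl (1.2 equiv), K2CO3, acetone, 0 °C → rt
Reagents that add atoms: chloromethyl methyl ether (MOMCl), COCCl
Why: Williamson-type O-alkylation of the acidic para-formyl phenol, giving a MOM ether that masks the phenol and serves as the second ortho-director in step 2.

Step 2
Reactants: 2 2-methoxy-4-(methoxymethoxy)benzaldehyde; 3 1-bromo-3-methylbut-2-ene (prenyl bromide)
Product: 7 2-methoxy-4-(methoxymethoxy)-3-(3-methylbut-2-en-1-yl)benzaldehyde, via amino alkoxide 4 (not isolated), via 3-lithio amino alkoxide 5 (not isolated), via prenylated amino alkoxide 6 (not isolated)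
Conditions: 1-methylpiperazine, n-BuLi, THF, −20 °C, then 2; n-BuLi, −20 → 0 °C; CuBr·SMe2 (10 mol %), 3, −78 °C → rt; H2O
Reagents that add atoms: none
Why: Comins-type in situ masking of the aldehyde as an α-amino alkoxide followed by directed ortho-metalation, in which the weakly directing piperazinyl alkoxide leaves the site flanked by OMe and OMOM as the preferred lithiation position and copper-catalysed SN2 allylation installs the linear prenyl group.

Step 3
Reactants: 7 2-methoxy-4-(methoxymethoxy)-3-(3-methylbut-2-en-1-yl)benzaldehyde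
Product: 8 2-methoxy-1-(2-methoxyethenyl)-4-(methoxymethoxy)-3-(3-methylbut-2-en-1-yl)benzene (E/Z mixture)
Conditions: MeOCH2PPh3Cl, KOtBu, THF, 0 °C → rt
Reagents that add atoms: (methoxymethyl)triphenylphosphonium chloride, COC[P+](c1ccccc1)(c1ccccc1)c1ccccc1.[Cl-]
Why: Wittig olefination with the methoxymethylene ylide gives the one-carbon-homologated enol ether, and its alkene geometry does not matter because both isomers converge in step 4.

Step 4
Reactants: 8 2-methoxy-1-(2-methoxyethenyl)-4-(methoxymethoxy)-3-(3-methylbut-2-en-1-yl)benzene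
Product: 10 2-Ar-prop-2-enal, via Mannich base 9 (not isolated)
Conditions: [Me2N=CH2]I (1.3 equiv), CH2Cl2, 0 °C → rt; sat. aq NaHCO3, rt
Reagents that add atoms: N,N-dimethylmethyleneiminium iodide (Eschenmoser's salt), C=[N+](C)C.[I-]; water, O
Why: Eschenmoser methylenation, that is Mannich aminomethylation of the enol ether at its aryl-bearing carbon, hydrolysis of the oxocarbenium ion and E1cB loss of dimethylamine from the acidic α-aryl aldehyde 9, which needs no acid that could touch MOM or prenyl.

Step 5
Reactants: 10 2-Ar-prop-2-enal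
Product: 11 (2S)-2-Ar-oxirane-2-carbaldehyde
Conditions: 2-[diphenyl(methyldiphenylsilyloxy)methyl]pyrrolidine (10 mol %, the enantiomer that furnishes the S epoxide), 30% aq H2O2 (3 equiv), toluene, 0 °C → rt
Reagents that add atoms: hydrogen peroxide, OO
Why: Iminium–enamine organocatalysis (asymmetric Weitz–Scheffer epoxidation of an α-substituted acrolein), in which hydroperoxide adds to the CH2 terminus and the shielded enamine closes onto the O–O bond from its open face to set the quaternary centre as S, while the nucleophilic oxidant leaves the electron-rich prenyl alkene alone.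

Step 6
Reactants: 11 (2S)-2-Ar-oxirane-2-carbaldehyde; 12 4-methoxy-6-methyl-2H-pyran-2-one
Product: 15 4-methoxy-6-{2-oxo-2-[(2S)-2-Ar-oxiran-2-yl]ethyl}-2H-pyran-2-one, via lithiated pyranone 13 (not isolated), via lithium alkoxide 14 (not isolated)
Conditions: 12, LiN(SiMe3)2, THF, −78 °C; 11, −78 °C; PhS(Cl)=NtBu (1.2 equiv), −78 °C; pH 7 buffer
Reagents that add atoms: none
Why: Vinylogous deprotonation of the pyranone methyl group, 1,2-addition to the non-enolisable aldehyde and Mukaiyama sulfinimidoyl chloride oxidation of the lithium alkoxide give the ketone without isolating the acid-labile benzylic epoxy alcohol, and the quaternary centre is not touched.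

Step 7
Reactants: 15 4-methoxy-6-{2-oxo-2-[(2S)-2-Ar-oxiran-2-yl]ethyl}-2H-pyran-2-one
Product: 18 (3S)-3-Ar-3,5-dihydroxy-7-methoxy-2,3-dihydro-4H-chromen-4-one, via ring-opened triketide ester 16 (not isolated), via acylresorcinol epoxide 17 (not isolated)
Conditions: NaOMe (1.05 equiv), degassed MeOH–THF 4:1 (0.02 M), 0 → 50 °C; AcOH (1.1 equiv)
Reagents that add atoms: none
Why: Proposed new method: methoxide opens the pyranone at the lactone carbonyl to ester 16, whose ester and diketone arms stay cis; the diketonate carbon closes ring A by a Claisen (Dieckmann-type) condensation that expels the same methoxide, the hindered ketone blocking the competing aldol (resorcylate) mode; one of the two equivalent phenoxides of 17 then opens the epoxide by SN2 attack at its unhindered CH2 (6-endo) to close ring C, so the C–O bond at the quaternary carbon is never broken and the S configuration is carried over; holding the base at one equivalent keeps free methoxide too low for intermolecular epoxide opening, because ring opening runs through the kinetically equivalent neutral pyranone/methoxide pair; the closest known reaction types are the biomimetic base-induced isomerisation of 6-acylmethyl-4-methoxy-2-pyranones to 2-acyl-5-methoxyresorcinols and the phenoxide opening of 2'-hydroxyaryl epoxy ketones in the Algar–Flynn–Oyamada manifold.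

Step 8
Reactants: 18 (3S)-3-Ar-3,5-dihydroxy-7-methoxy-2,3-dihydro-4H-chromen-4-one
Product: 19 (3S)-3,5-dihydroxy-3-[4-hydroxy-2-methoxy-3-(3-methylbut-2-en-1-yl)phenyl]-7-methoxy-2,3-dihydro-4H-chromen-4-one
Conditions: p-TsOH·H2O (20 mol %), MeOH, 40 °C
Reagents that add atoms: none
Why: Acid-catalysed transacetalisation of the aryl MOM ether to methanol, in which the adjacent chelated carbonyl disfavours ionisation of the tertiary carbinol, so C-3 stays S and the prenyl group survives the mild acid.

## Compound list
1 | 4-hydroxy-2-methoxybenzaldehyde | COc1cc(O)ccc1C=O | starting material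
2 | 2-methoxy-4-(methoxymethoxy)benzaldehyde | COCOc1ccc(C=O)c(OC)c1 | intermediate
3 | 1-bromo-3-methylbut-2-ene (prenyl bromide) | CC(C)=CCBr | starting material
4 | lithium [2-methoxy-4-(methoxymethoxy)phenyl](4-methylpiperazin-1-yl)methanolate (racemic) | [Li+].[O-]C(N1CCN(C)CC1)c1ccc(OCOC)cc1OC | intermediate
5 | lithium [3-lithio-2-methoxy-4-(methoxymethoxy)phenyl](4-methylpiperazin-1-yl)methanolate (racemic) | [Li+].[O-]C(N1CCN(C)CC1)c1ccc(OCOC)c([Li])c1OC | intermediate
6 | lithium Ar(4-methylpiperazin-1-yl)methanolate (racemic) | [Li+].[O-]C(N1CCN(C)CC1)c1ccc(OCOC)c(CC=C(C)C)c1OC | intermediate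
7 | 2-methoxy-4-(methoxymethoxy)-3-(3-methylbut-2-en-1-yl)benzaldehyde | COCOc1ccc(C=O)c(OC)c1CC=C(C)C | intermediate
8 | 2-methoxy-1-(2-methoxyethenyl)-4-(methoxymethoxy)-3-(3-methylbut-2-en-1-yl)benzene (E/Z mixture) | COC=Cc1ccc(OCOC)c(CC=C(C)C)c1OC | intermediate
9 | 3-(dimethylamino)-2-Ar-propanal (racemic) | CN(C)CC(C=O)c1ccc(OCOC)c(CC=C(C)C)c1OC | intermediate
10 | 2-Ar-prop-2-enal | C=C(C=O)c1ccc(OCOC)c(CC=C(C)C)c1OC | intermediate
11 | (2S)-2-Ar-oxirane-2-carbaldehyde | O=C[C@]1(c2ccc(OCOC)c(CC=C(C)C)c2OC)CO1 | intermediate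
12 | 4-methoxy-6-methyl-2H-pyran-2-one | COC1=CC(=O)OC(C)=C1 | starting material
13 | 6-(lithiomethyl)-4-methoxy-2H-pyran-2-one | [Li]CC1=CC(OC)=CC(=O)O1 | intermediate
14 | lithium 1-[(2S)-2-Ar-oxiran-2-yl]-2-(4-methoxy-2-oxo-2H-pyran-6-yl)ethan-1-olate (both carbinol epimers) | [Li+].[O-]C(CC1=CC(OC)=CC(=O)O1)[C@]1(c2ccc(OCOC)c(CC=C(C)C)c2OC)CO1 | intermediate
15 | 4-methoxy-6-{2-oxo-2-[(2S)-2-Ar-oxiran-2-yl]ethyl}-2H-pyran-2-one | COC1=CC(=O)OC(CC(=O)[C@]2(c3ccc(OCOC)c(CC=C(C)C)c3OC)CO2)=C1 | intermediate
16 | methyl (2E)-3-methoxy-5,7-dioxo-7-[(2S)-2-Ar-oxiran-2-yl]hept-2-enoate | COC(=O)/C=C(/OC)CC(=O)CC(=O)[C@]1(c2ccc(OCOC)c(CC=C(C)C)c2OC)CO1 | intermediate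
17 | (2,6-dihydroxy-4-methoxyphenyl)[(2S)-2-Ar-oxiran-2-yl]methanone | COc1cc(O)c(C(=O)[C@]2(c3ccc(OCOC)c(CC=C(C)C)c3OC)CO2)c(O)c1 | intermediate
18 | (3S)-3-Ar-3,5-dihydroxy-7-methoxy-2,3-dihydro-4H-chromen-4-one | COc1cc(O)c2c(c1)OC[C@@](O)(c1ccc(OCOC)c(CC=C(C)C)c1OC)C2=O | intermediate
19 | (3S)-3,5-dihydroxy-3-[4-hydroxy-2-methoxy-3-(3-methylbut-2-en-1-yl)phenyl]-7-methoxy-2,3-dihydro-4H-chromen-4-one | COc1cc(O)c2c(c1)OC[C@@](O)(c1ccc(O)c(CC=C(C)C)c1OC)C2=O | target

## Step count and risks
Total step count: 8. Longest linear sequence: 8 steps (1 → 19); 3 and 12 are bought.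

**Step 7 (most likely to fail).** The epoxide may be lost to methanolysis or to 5-exo closure to a benzofuranone before or instead of the 6-endo closure, or the pyranone anion may resist opening. The fallback closes ring C on a bought ring A; it sets out from 7 and comes back at 18.
- Thiazolium-carbene-catalysed hydroxymethylation of 7 with paraformaldehyde (iPr2NEt, THF, 60 °C) gives 2-hydroxy-1-Ar-ethan-1-one F1.
- Mitsunobu etherification (PPh3, DIAD, THF) of F1 with purchased 2,6-dihydroxy-4-methoxybenzaldehyde gives 2-hydroxy-4-methoxy-6-(2-Ar-2-oxoethoxy)benzaldehyde F2.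
- An enantioselective intramolecular crossed aldehyde–ketone benzoin reaction closes ring C, sets C-3 and delivers 18. It uses a chiral aminoindanol-derived triazolium precatalyst (the enantiomer that gives S) and Et3N.

**Step 5.** The method is proven for α-alkylacroleins. With an α-aryl group the enamine geometry, and therefore both the ee and the sense of induction, is uncertain, and 10 can dimerise. The fallback replaces organocatalysis by a hydroxyl-directed epoxidation with a predictable sense; it sets out from 10 and comes back at 11.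
- Luche reduction (NaBH4, CeCl3·7H2O, MeOH, 0 °C) gives 2-Ar-prop-2-en-1-ol F3.
- Sharpless asymmetric epoxidation (Ti(OiPr)4 10 mol %, D-(−)-diisopropyl tartrate 12 mol %, tBuOOH, 4 Å sieves, CH2Cl2, −25 °C) reacts only at the allylic alcohol, not at the prenyl alkene. It gives [(2R)-2-Ar-oxiran-2-yl]methanol F4.
- F4 is taken crude into a Parikh–Doering oxidation (SO3·pyridine, DMSO, Et3N). The same spatial arrangement is then named 2S, and the product is 11.

**Step 6.** Alkoxide 14 can undergo Payne rearrangement, or the oxidant can be consumed by the acidic product. The fallback joins the fragments at the ester oxidation level, so the epoxide always carries an electron-withdrawing group. It sets out from 11 and comes back at 15.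
- Pinnick oxidation (NaClO2, NaH2PO4, 2-methylbut-2-ene, tBuOH–H2O) with a basic work-up gives sodium (2S)-2-Ar-oxirane-2-carboxylate F5.
- MeI in DMF converts F5 into methyl (2S)-2-Ar-oxirane-2-carboxylate F6.
- Claisen acylation of two equivalents of 13 with F6 (THF, −78 → −20 °C) gives 15.

## Further compounds
F1 | step 7 | 2-hydroxy-1-Ar-ethan-1-one | OCC(=O)c1ccc(OCOC)c(CC=C(C)C)c1OC
F2 | step 7 | 2-hydroxy-4-methoxy-6-(2-Ar-2-oxoethoxy)benzaldehyde | COc1cc(O)c(C=O)c(OCC(=O)c2ccc(OCOC)c(CC=C(C)C)c2OC)c1
F3 | step 5 | 2-Ar-prop-2-en-1-ol | C=C(CO)c1ccc(OCOC)c(CC=C(C)C)c1OC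
F4 | step 5 | [(2R)-2-Ar-oxiran-2-yl]methanol | OC[C@]1(c2ccc(OCOC)c(CC=C(C)C)c2OC)CO1
F5 | step 6 | sodium (2S)-2-Ar-oxirane-2-carboxylate | [Na+].[O-]C(=O)[C@]1(c2ccc(OCOC)c(CC=C(C)C)c2OC)CO1
F6 | step 6 | methyl (2S)-2-Ar-oxirane-2-carboxylate | COC(=O)[C@]1(c2ccc(OCOC)c(CC=C(C)C)c2OC)CO1
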